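The runs are calculated with made-up constants.

I started from the constants, and the runs gave me one of them: while E lasted in the ochre run, J fell from 70 % to 49 % between 2.00 min and 3.00 min, a reading of 0.357 min⁻¹ for first-order loss. The decision was whether a flask at 0.800 equiv of E should keep that charge and its 10 min.

| setting | blue | ochre | grey | flask |
|---|---|---|---|---|
| J | 0.24 M (fed, over 2.0 min) | 0.24 M (fed, over 2.0 min) | 0.36 M (fed, over 2.0 min) | 0.24 M (fed, over 2.0 min) |
| E | 0.40 equiv | 1.6 equiv | 0.80 equiv | 0.800 equiv |
| remark | run made earlier | run made earlier | run made earlier |  |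
| time |  |  |  | 10 min |

| run | time / min | J / % | X / % |
|---|---|---|---|
| blue | 0.667 | 29 | 5 |
| blue | 2.00 | 72 | 25 |
| blue | 3.00 | 75 | 22 |
| blue | 5.00 | 72 | 23 |
| blue | 8.00 | 74 | 26 |
| blue | 10.0 | 75 | 26 |
| blue | 12.0 | 74 | 25 |
| ochre | 0.667 | 31 | 6 |
| ochre | 2.00 | 70 | 27 |
| ochre | 3.00 | 49 | 52 |
| ochre | 5.00 | 31 | 68 |
| ochre | 8.00 | 30 | 66 |
| ochre | 10.0 | 33 | 66 |
| ochre | 12.0 | 30 | 66 |
| grey | 1.00 | 44 | 8 |
| grey | 2.00 | 69 | 28 |
| grey | 3.00 | 53 | 43 |
| grey | 6.00 | 56 | 44 |
| grey | 12.0 | 58 | 42 |

(each reading ± 1.5 percentage points)

- candidate steps: J <-> Q; Q <-> D; E + Q -> X; E + D -> L; E -> Z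
- the reaction counts as stopped when no species that holds the J changes by six tenths of a point or more over the second half of the time
- percentages count the whole charge, also what has not yet gone in

- the state of affairs at 10 min: stopped, and by what, or still going (forward and back rates have come level / E has run out first / it is still moving / all of J has reacted)
- how much of the J has reacted by 10 min
- how much X there is at 10 min, in percent of the J charged

I froze one thing: I assumed that E passes into Z with that same constant, and that each J turned into X costs one E. In fractions of the J charged, the ratio of E to J then falls steadily after the feed, and J stops when E reaches zero. The log of J at the end of the feed over J at the stop then equals that ratio at the end of the feed. I called this log the reach and took it as a straight line in the E charged. Both losses in this reckoning are first-order, so the molarity of J drops out of it and runs of different charge can stand on one line.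

The last readings of J in the ochre run averaged 31.0 %, a reach of 0.815. Those of the grey run averaged 57.0 %, a reach of 0.191. The reach gained per equivalent of E charged, the slope of the line, was therefore 0.779, and the line reaches zero at 0.555. Blue, charged with less than that at 0.40 equiv, stayed flat after its feed. I read the flask from grey's equivalents: conversion 43.0 %. I kept the charge; with the ratio falling at 0.357 min⁻¹, the stop lay 0.536 min after the feed, well within the 10 min.

The forecast was: E has run out first, with conversion 43.5 % (40.5 % to 46.5 %) and X 42 % (39 % to 45 %), holding that “E is also being lost on its own”.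

The flask gave: E has run out first, with conversion 44.3 % and X 42.7 %, and E at 0 % of its charge. X moves 5 points, past the forecast's range, at 0.679 equiv or 0.932 equiv of E. With its slope of 0.779, the line gave this flask a reach of 0.191; in the flask, J went from 69.3 % to 55.7 %, a reach of 0.218.

    J ⇌ Q (K = 0.00690, k = 0.00670 s⁻¹)
    Q ⇌ D (K = 0.350, k = 0.330 s⁻¹)
    E + Q → X (k = 580 M⁻¹ s⁻¹)
    E + D → L (k = 6700 M⁻¹ s⁻¹)
    E → Z (k = 0.00610 s⁻¹)

At 3.20 equiv of E, the line gives a reach of 2.06, so J from ochre's 70 % stops at 8.91 %. The computed flask stands at J 9.22 %, X 89.7 % and E 0 %.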